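**Assumption:** the Rh/(S)-SEGPHOS catalyst is taken to deliver the aryl group to the face of 2 that gives the (4S) lactone, by analogy with unsubstituted coumarin. If the opposite sense operates, (R)-SEGPHOS is used and nothing else changes.

## Structural features

Gnetulin (15) is a 2,3-dihydro-1H-indene. Ring A is the fused benzene ring (C3a, C4–C7, C7a) with hydroxyl groups at C4 and C6; ring B is the five-membered carbocycle (C1, C2, C3, C3a, C7a). C1 carries an exocyclic 4-hydroxy-3-methoxybenzylidene group of E geometry (aryl trans to C7a, cis to C2), C2 a 3,5-dihydroxyphenyl group and C3 a 4-hydroxy-3-methoxyphenyl group. C2 and C3 are adjacent stereocentres, both S, with the two aryl groups trans; C3 is doubly benzylic, C2 is benzylic and allylic. The fragile points are the C2–H bond (its loss as a proton, or toward a cation at C1, moves the alkene into ring B and then erases C3 as well), the electron-rich stilbene unit (easily protonated and then trapped by the C2 aryl ring), and six phenols, of which only the two on the guaiacyl rings keep a neighbouring methyl ether. The real difficulty is coupled: the absolute configuration of the trans-diaryl pair, and a trisubstituted exocyclic alkene of fixed geometry placed directly beside the labile C2, both to be made without a cation or anion at C1–C3. The feature exploited is in ring A: C4–O, C6–O and C7a are mutually meta, so ring A is a phloroglucinol whose third oxygen has been replaced by C1. An oxygen placed on C7a can therefore first be a ring oxygen bonded to C1 (a six-membered lactone holding C1, C2 and C3) and later a leaving group for the C7a–C1 bond.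

## Logic of the disconnections

Atom labels C1–C7a are those of 15 and are kept for the same atoms in every intermediate.

15 to 14: the six O–CH2Ph bonds are cut. Benzyl is the one ether that can be told apart from the two methyl ethers without hydrogenation. The forward step must cleave six ethers with a Lewis acid at low temperature without protonating the stilbene.

14 to 13 (key): the C7a–C1 bond is cut, the exocyclic alkene becomes an alkyne (C1 and the benzylidene carbon) and C7a receives a triflate. This is the only bond of ring B that can be made with both stereocentres already in place and untouched, and syn addition across the alkyne fixes the E geometry. Ring B disappears and 13 is an open chain on a phenol-derived arene. The forward step needs 5-exo-dig insertion faster than reduction of the aryl–palladium bond, and hydride capture faster than isomerisation of the alkenyl–palladium bond.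

13 to 12: the O–S bond is cut; the oxygen on C7a becomes a free phenol. The forward step only needs a mild sulfonylation.

12 to 10 and 11: the alkyne C–aryl bond is cut. This removes one aryl ring as a commercial iodide; the forward coupling must run at room temperature beside a free phenol.

10 to 8 (through 9): the terminal alkyne carbon is removed and C1 returns to the aldehyde level, where it closes onto the C7a oxygen. This reveals the six-membered ring C (O, C1, C2, C3, C3a, C7a); ring B of 15 is this ring with the oxygen excised. The forward one-carbon homologation must not epimerise C2, which is α to the aldehyde.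

8 to 7: the C1–H bond is cut, giving the lactone. The forward reduction must stop at the lactol.

7 to 4 and 5 (through 6): the C2–aryl bond is cut. In the lactone C2 is α to the carbonyl, so it can be arylated as an enolate and equilibrated to trans under control of C3. The forward step needs an enolate mild enough not to fragment the aryl ester.

4 to 2 and 3: the C3–aryl bond is cut. C3 is the β-carbon of a coumarin, so the absolute configuration comes from a catalytic asymmetric conjugate addition to a flat, achiral heterocycle. The forward step must overcome the peri C4–O substituent and the electron-rich lactone.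

2 to 1: the two O–benzyl bonds on ring A are cut, leading to a commercial phloroglucinol-derived coumarin in which all three oxygens of ring A are already differentiated.

## Other disconnections considered

Alternative 1: the first idea is the biomimetic cut of C1–C2 and C3–C3a. One-electron oxidation of isorhapontigenin A1 (FeCl3 or a peroxidase with H2O2) would give radicals that couple to the bis(quinone methide) A2; Friedel–Crafts closure and tautomerisation would give 15. The radical is delocalised over oxygen, the ring and the benzylic carbon, so several dimer connectivities compete. The coupling also occurs away from any chiral catalyst, so A2 would form as a meso/dl mixture and 15 as a racemate. It is the shortest plan but cannot deliver one enantiomer.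

Alternative 2: cut C2–C3. Acid would ionise the carbinol A3 to a p-alkoxybenzyl cation at C3, the stilbene alkene would attack it (5-endo), and the C1 cation would be trapped by a thiol; oxidation to the sulfone A4 and a Ramberg–Bäcklund reaction would give the alkene. The trans relation follows from the cyclisation, but it runs through free planar cations at C3 and C1 with no binding site for a chiral controller. The alkene costs three further operations and its geometry rests on the extrusion step.

Alternative 3: cut C3–aryl in a ketone. Rhodium-catalysed asymmetric conjugate addition of 3 to the indenone A5 would give the trans indanone A6 after equilibration of C2. The stereocentres would be set as in the chosen plan, but C1 is then a hindered ketone flanked by the acidic C2–H. Ylides would enolise it. Addition of a benzyl organometallic followed by loss of water would partition toward the ring, because losing C2–H gives a tetrasubstituted, doubly conjugated alkene; that erases C2 and leaves the geometry uncontrolled. In the chosen plan the same carbonyl carbon becomes an alkyne carbon before ring B exists.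

Key step: step 8

## Route

Step 1
Reactants: 1 5,7-dihydroxy-2H-chromen-2-one
Product: 2 5,7-bis(benzyloxy)-2H-chromen-2-one
Conditions: BnBr (2.4 equiv), K2CO3 (3 equiv), DMF, 60 °C
Reagents that add atoms: benzyl bromide, BrCc1ccccc1
Why: Williamson ether synthesis on two acidic phenols; the lactone is untouched. Benzyl survives the organometallic, hydride and palladium/formate steps and is later removed by BCl3 without touching methyl ethers.

Step 2
Reactants: 2 5,7-bis(benzyloxy)-2H-chromen-2-one; 3 [4-(benzyloxy)-3-methoxyphenyl]boronic acid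
Product: 4 (4S)-5,7-bis(benzyloxy)-4-[4-(benzyloxy)-3-methoxyphenyl]-3,4-dihydro-2H-chromen-2-one
Conditions: Rh(acac)(C2H4)2 (3 mol %), (S)-SEGPHOS (3.3 mol %), 3 (5 equiv, in portions), 1,4-dioxane/H2O (10:1), 60 °C
Reagents that add atoms: none
Why: Rhodium-catalysed asymmetric 1,4-addition of an arylboronic acid to a coumarin: transmetalation gives an aryl–rhodium species (monovalent rhodium), the C3=C4 bond inserts inside the SEGPHOS pocket (enantio-determining; sets C4 of the lactone, which is C3 of 15), and water protonates the oxa-π-allyl rhodium. The neutral aqueous medium leaves lactone and benzyl ethers intact.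

Step 3
Reactants: 4 (4S)-5,7-bis(benzyloxy)-4-[4-(benzyloxy)-3-methoxyphenyl]-3,4-dihydro-2H-chromen-2-one; 5 1,3-bis(benzyloxy)-5-bromobenzene
Product: 7 (3S,4S)-5,7-bis(benzyloxy)-4-[4-(benzyloxy)-3-methoxyphenyl]-3-[3,5-bis(benzyloxy)phenyl]-3,4-dihydro-2H-chromen-2-one, via chlorozinc enolate 6 (not isolated)
Conditions: LiN(SiMe3)2, THF, −78 °C; ZnCl2, −78 °C → rt; 5, Pd(dba)2 (5 mol %), P(t-Bu)3 (5 mol %), rt → 50 °C; aq. NH4Cl; then DBU (cat.), CH2Cl2, rt
Reagents that add atoms: zinc chloride, Cl[Zn]Cl (zinc and chlorine appear only in intermediate 6)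
Why: Palladium-catalysed α-arylation of a lactone zinc enolate (Negishi-type coupling of a Reformatsky-type enolate): oxidative addition of 5, transmetalation, reductive elimination. The new centre (C3 of the lactone, C2 of 15) is acidic and is set under thermodynamic control by the fixed C4 centre; the DBU treatment should funnel any cis isomer to the trans lactone. The zinc enolate is weakly basic, which limits ketene-forming fragmentation of the aryl ester.

Step 4
Reactants: 7 (3S,4S)-5,7-bis(benzyloxy)-4-[4-(benzyloxy)-3-methoxyphenyl]-3-[3,5-bis(benzyloxy)phenyl]-3,4-dihydro-2H-chromen-2-one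
Product: 8 (3S,4S)-5,7-bis(benzyloxy)-4-[4-(benzyloxy)-3-methoxyphenyl]-3-[3,5-bis(benzyloxy)phenyl]-3,4-dihydro-2H-chromen-2-ol (both C2 epimers)
Conditions: i-Bu2AlH (1.2 equiv), CH2Cl2, −78 °C; aq. KNaC4H4O6
Reagents that add atoms: none
Why: Partial reduction of an aryl lactone to the lactol; the aluminium hemiacetal is stable at −78 °C, so over-reduction is not expected. No existing stereocentre is touched, and the lactol carbon is lost as a stereocentre in step 5.

Step 5
Reactants: 8 (3S,4S)-5,7-bis(benzyloxy)-4-[4-(benzyloxy)-3-methoxyphenyl]-3-[3,5-bis(benzyloxy)phenyl]-3,4-dihydro-2H-chromen-2-ol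
Product: 10 3,5-bis(benzyloxy)-2-{(1S,2R)-1-[4-(benzyloxy)-3-methoxyphenyl]-2-[3,5-bis(benzyloxy)phenyl]but-3-yn-1-yl}phenol, via ring-opened hydroxy aldehyde 9 (not isolated)
Conditions: Me3SiCHN2 (2.5 equiv), LiN(i-Pr)2 (2.5 equiv), THF, −78 °C → 0 °C; aq. NH4Cl
Reagents that add atoms: (trimethylsilyl)diazomethane, C[Si](C)(C)C=[N+]=[N-]
Why: Colvin rearrangement: the lactolate opens to the phenoxide aldehyde 9, the lithiated diazo reagent adds, Peterson elimination gives a diazoalkene, loss of N2 gives an alkylidene carbene and a 1,2-hydrogen shift gives the alkyne. At −78 °C addition should outrun enolisation, so the α-aryl centre is kept. Its descriptor becomes R in 10 only because ethynyl ranks below aryl; no bond to it is broken.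

Step 6
Reactants: 10 3,5-bis(benzyloxy)-2-{(1S,2R)-1-[4-(benzyloxy)-3-methoxyphenyl]-2-[3,5-bis(benzyloxy)phenyl]but-3-yn-1-yl}phenol; 11 1-(benzyloxy)-4-iodo-2-methoxybenzene
Product: 12 3,5-bis(benzyloxy)-2-{(1S,2S)-1,4-bis[4-(benzyloxy)-3-methoxyphenyl]-2-[3,5-bis(benzyloxy)phenyl]but-3-yn-1-yl}phenol
Conditions: 11 (1.2 equiv), Pd(PPh3)2Cl2 (3 mol %), CuI (6 mol %), Et3N/THF, rt, degassed
Reagents that add atoms: none
Why: Sonogashira coupling of a terminal alkyne with an aryl iodide at room temperature; the free phenol and the propargylic centre are tolerated by the amine base. The descriptor returns to S because arylethynyl outranks the aryl group.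

Step 7
Reactants: 12 3,5-bis(benzyloxy)-2-{(1S,2S)-1,4-bis[4-(benzyloxy)-3-methoxyphenyl]-2-[3,5-bis(benzyloxy)phenyl]but-3-yn-1-yl}phenol
Product: 13 3,5-bis(benzyloxy)-2-{(1S,2S)-1,4-bis[4-(benzyloxy)-3-methoxyphenyl]-2-[3,5-bis(benzyloxy)phenyl]but-3-yn-1-yl}phenyl trifluoromethanesulfonate
Conditions: PhNTf2 (1.3 equiv), Et3N, DMAP (cat.), CH2Cl2, 0 °C → rt
Reagents that add atoms: N-phenylbis(trifluoromethanesulfonimide), O=S(=O)(N(c1ccccc1)S(=O)(=O)C(F)(F)F)C(F)(F)F
Why: O-sulfonylation of the only free phenol turns the former lactone oxygen on C7a into a leaving group; the mild triflyl donor does not attack the electron-rich alkyne or arenes.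

Step 8
Reactants: 13 3,5-bis(benzyloxy)-2-{(1S,2S)-1,4-bis[4-(benzyloxy)-3-methoxyphenyl]-2-[3,5-bis(benzyloxy)phenyl]but-3-yn-1-yl}phenyl trifluoromethanesulfonate
Product: 14 (1E,2S,3S)-4,6-bis(benzyloxy)-1-[4-(benzyloxy)-3-methoxybenzylidene]-3-[4-(benzyloxy)-3-methoxyphenyl]-2-[3,5-bis(benzyloxy)phenyl]-2,3-dihydro-1H-indene
Conditions: Pd(OAc)2 (5 mol %), PPh3 (12 mol %), HCO2Na (2 equiv), DMF, 80 °C
Reagents that add atoms: none
Why: Zerovalent palladium inserts into the C7a–O bond of the triflate; the divalent arylpalladium species binds the tethered alkyne and adds across it in syn fashion, then formate replaces triflate on palladium, loses CO2 and the hydride is transferred to the alkenyl carbon with retention. The closest known reaction type is the hydride-terminated (reductive) cyclocarbopalladation of aryl halides and triflates that carry an alkyne. Ring B closes through the new C7a–C1 bond in the 5-exo-dig mode; 6-endo closure with syn addition would need a trans double bond inside a six-membered ring. No stereocentre is created: the syn addition places palladium, and then hydrogen, cis to C7a, so the aryl group on the benzylidene carbon is trans to C7a and cis to C2, which is E. C2 and C3 are spectators, because the medium holds only formate as base and no acid, so the propargylic, benzylic C2–H is not touched. The step needs insertion to be faster than formate reduction of the arylpalladium intermediate, and hydride capture to be faster than isomerisation of the alkenylpalladium intermediate. The four-atom tether and the cationic character of the arylpalladium triflate favour fast insertion, and excess formate favours fast capture. Net, the six-membered lactone ring of 7 has become ring B by loss of its oxygen.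

Step 9
Reactants: 14 (1E,2S,3S)-4,6-bis(benzyloxy)-1-[4-(benzyloxy)-3-methoxybenzylidene]-3-[4-(benzyloxy)-3-methoxyphenyl]-2-[3,5-bis(benzyloxy)phenyl]-2,3-dihydro-1H-indene
Product: 15 gnetulin, (1E,2S,3S)-2-(3,5-dihydroxyphenyl)-1-(4-hydroxy-3-methoxybenzylidene)-3-(4-hydroxy-3-methoxyphenyl)-2,3-dihydro-1H-indene-4,6-diol
Conditions: BCl3 (1 M in CH2Cl2, 15 equiv), C6HMe5 (20 equiv), CH2Cl2, −78 °C; then MeOH
Reagents that add atoms: none
Why: Lewis-acid debenzylation with pentamethylbenzene as benzyl-cation scavenger; aryl benzyl ethers cleave at −78 °C while aryl methyl ethers do not. The method is non-reductive, so the stilbene alkene is kept, and the low temperature and scavenger should protect the electron-rich rings and both stereocentres.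

## Compound list

1 | 5,7-dihydroxy-2H-chromen-2-one | O=c1ccc2c(O)cc(O)cc2o1 | starting material
2 | 5,7-bis(benzyloxy)-2H-chromen-2-one | O=c1ccc2c(OCc3ccccc3)cc(OCc3ccccc3)cc2o1 | intermediate
3 | [4-(benzyloxy)-3-methoxyphenyl]boronic acid | COc1cc(B(O)O)ccc1OCc1ccccc1 | starting material
4 | (4S)-5,7-bis(benzyloxy)-4-[4-(benzyloxy)-3-methoxyphenyl]-3,4-dihydro-2H-chromen-2-one | O=C1Oc2cc(OCc3ccccc3)cc(OCc3ccccc3)c2[C@H](c2ccc(OCc3ccccc3)c(OC)c2)C1 | intermediate
5 | 1,3-bis(benzyloxy)-5-bromobenzene | Brc1cc(OCc2ccccc2)cc(OCc2ccccc2)c1 | starting material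
6 | chlorozinc enolate of 4, chloro{[(4S)-5,7-bis(benzyloxy)-4-[4-(benzyloxy)-3-methoxyphenyl]-4H-chromen-2-yl]oxy}zinc | Cl[Zn]OC1=C[C@@H](c2ccc(OCc3ccccc3)c(OC)c2)c2c(OCc3ccccc3)cc(OCc3ccccc3)cc2O1 | intermediate
7 | (3S,4S)-5,7-bis(benzyloxy)-4-[4-(benzyloxy)-3-methoxyphenyl]-3-[3,5-bis(benzyloxy)phenyl]-3,4-dihydro-2H-chromen-2-one | O=C1Oc2cc(OCc3ccccc3)cc(OCc3ccccc3)c2[C@H](c2ccc(OCc3ccccc3)c(OC)c2)[C@H]1c1cc(OCc2ccccc2)cc(OCc2ccccc2)c1 | intermediate
8 | (3S,4S)-5,7-bis(benzyloxy)-4-[4-(benzyloxy)-3-methoxyphenyl]-3-[3,5-bis(benzyloxy)phenyl]-3,4-dihydro-2H-chromen-2-ol (both C2 epimers) | OC1Oc2cc(OCc3ccccc3)cc(OCc3ccccc3)c2[C@H](c2ccc(OCc3ccccc3)c(OC)c2)[C@H]1c1cc(OCc2ccccc2)cc(OCc2ccccc2)c1 | intermediate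
9 | (2S,3S)-3-[2,4-bis(benzyloxy)-6-hydroxyphenyl]-3-[4-(benzyloxy)-3-methoxyphenyl]-2-[3,5-bis(benzyloxy)phenyl]propanal | Oc1cc(OCc2ccccc2)cc(OCc2ccccc2)c1[C@H](c1ccc(OCc2ccccc2)c(OC)c1)[C@H](C=O)c1cc(OCc2ccccc2)cc(OCc2ccccc2)c1 | intermediate
10 | 3,5-bis(benzyloxy)-2-{(1S,2R)-1-[4-(benzyloxy)-3-methoxyphenyl]-2-[3,5-bis(benzyloxy)phenyl]but-3-yn-1-yl}phenol | Oc1cc(OCc2ccccc2)cc(OCc2ccccc2)c1[C@H](c1ccc(OCc2ccccc2)c(OC)c1)[C@H](C#C)c1cc(OCc2ccccc2)cc(OCc2ccccc2)c1 | intermediate
11 | 1-(benzyloxy)-4-iodo-2-methoxybenzene | COc1cc(I)ccc1OCc1ccccc1 | starting material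
12 | 3,5-bis(benzyloxy)-2-{(1S,2S)-1,4-bis[4-(benzyloxy)-3-methoxyphenyl]-2-[3,5-bis(benzyloxy)phenyl]but-3-yn-1-yl}phenol | Oc1cc(OCc2ccccc2)cc(OCc2ccccc2)c1[C@H](c1ccc(OCc2ccccc2)c(OC)c1)[C@H](C#Cc1ccc(OCc2ccccc2)c(OC)c1)c1cc(OCc2ccccc2)cc(OCc2ccccc2)c1 | intermediate
13 | 3,5-bis(benzyloxy)-2-{(1S,2S)-1,4-bis[4-(benzyloxy)-3-methoxyphenyl]-2-[3,5-bis(benzyloxy)phenyl]but-3-yn-1-yl}phenyl trifluoromethanesulfonate | O=S(=O)(Oc1cc(OCc2ccccc2)cc(OCc2ccccc2)c1[C@H](c1ccc(OCc2ccccc2)c(OC)c1)[C@H](C#Cc1ccc(OCc2ccccc2)c(OC)c1)c1cc(OCc2ccccc2)cc(OCc2ccccc2)c1)C(F)(F)F | intermediate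
14 | (1E,2S,3S)-4,6-bis(benzyloxy)-1-[4-(benzyloxy)-3-methoxybenzylidene]-3-[4-(benzyloxy)-3-methoxyphenyl]-2-[3,5-bis(benzyloxy)phenyl]-2,3-dihydro-1H-indene | COc1cc(/C=C2/c3cc(OCc4ccccc4)cc(OCc4ccccc4)c3[C@H](c3ccc(OCc4ccccc4)c(OC)c3)[C@H]2c2cc(OCc3ccccc3)cc(OCc3ccccc3)c2)ccc1OCc1ccccc1 | intermediate
15 | gnetulin, (1E,2S,3S)-2-(3,5-dihydroxyphenyl)-1-(4-hydroxy-3-methoxybenzylidene)-3-(4-hydroxy-3-methoxyphenyl)-2,3-dihydro-1H-indene-4,6-diol | COc1cc(/C=C2/c3cc(O)cc(O)c3[C@H](c3ccc(O)c(OC)c3)[C@H]2c2cc(O)cc(O)c2)ccc1O | target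

## Step count and least certain steps

Total step count: 9. Longest linear sequence: 9 steps (1 to 15).

Step 8 (key). The most likely failures are hydride transfer to the arylpalladium intermediate before the alkyne has inserted (formate is present from the start), and stereomutation of the electron-rich alkenylpalladium intermediate or palladium hydride re-addition that moves the alkene into ring B and destroys C2. Fallback: a Mizoroki–Heck closure, which uses no hydride donor and forms no alkenylpalladium species. It sets out from 10 and returns at 14. Hydroboration of 10 with pinacolborane (Cp2Zr(H)Cl as catalyst) should give the (E)-alkenylboronate F1; Suzuki–Miyaura coupling of F1 with 11 (Pd(PPh3)4, aqueous K2CO3) the (E)-alkene phenol F2; and PhNTf2 with Et3N the aryl triflate F3. A 5-exo-trig Heck cyclisation of F3 (Pd(OAc)2, 1,3-bis(diphenylphosphino)propane, Et3N, DMF, 80 °C) should then give 14: syn insertion, rotation and syn β-hydride elimination (the only β-hydrogen sits on C1) turn the E-alkene into the E-benzylidene.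

Step 2. The likely failure is slow or incomplete insertion, because the C5 benzyloxy group is peri to C4 and two donor oxygens lower the electrophilicity of the lactone, so protodeboronation of 3 takes over. Fallback: separate the C–C bond formation from the stereo-induction. It sets out from 2 and 3 and returns at 4. Oxidative Heck-type arylation of 2 with 3 (Pd(OAc)2, 1,10-phenanthroline, O2, DMF), which is achiral and can be forced, should give the 4-arylcoumarin F4. Copper hydride conjugate reduction of F4 (Cu(OAc)2, the DTBM-SEGPHOS enantiomer that leads to the 4S product, (EtO)2MeSiH, t-BuOH, toluene) then sets C4 by delivery of the small hydride.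

Step 3. The likely failures are fragmentation of the aryl ester enolate to a ketene phenoxide, proton exchange between product and enolate that stalls conversion, or a second arylation. Fallback: reverse the polarity at the α-carbon. It sets out from 4 and returns at 7. Bromination of the silyl ketene acetal of 4 (LiN(SiMe3)2, Me3SiCl; then N-bromosuccinimide) should give the α-bromo lactone F5, and nickel-catalysed coupling with the arylboronic acid F6 (Ni(PPh3)4, K3PO4, toluene) should give 7; the trans relation again follows by equilibration.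

Step 5. The likely failure is epimerisation of the α-aryl aldehyde carbon by reversible enolisation under the strongly basic conditions before the diazo reagent has added; in the ring-opened form neither epimer is favoured, so purity at C2 of 15 would erode. Fallback: a Corey–Fuchs sequence whose first stage is not basic. It sets out from 8 and returns at 10. CBr4, PPh3 and Zn in CH2Cl2 should convert the open form of 8 into the 1,1-dibromoalkene F7; n-BuLi (3.3 equiv) in THF at −78 °C then gives 10 by bromine–lithium exchange and Fritsch–Buttenberg–Wiechell rearrangement.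

Step 9. The likely failures are protonation of the electron-rich exocyclic stilbene by HCl formed in the flask, followed by capture of the benzylic cation by the neighbouring resorcinol ring or by migration of the alkene into ring B, and partial loss of a guaiacyl methyl group through boron chelation between adjacent oxygens. Fallback: change the order so that the stilbene never meets the Lewis acid. It sets out from 13 and returns at 15. The same BCl3/pentamethylbenzene treatment applied to 13 should give the hexaphenol aryl triflate F8, and reductive cyclisation of F8 under the conditions of step 8 gives 15 directly.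

## Further compounds

F1 | step 8 | 3,5-bis(benzyloxy)-2-{(1S,2S,3E)-1-[4-(benzyloxy)-3-methoxyphenyl]-2-[3,5-bis(benzyloxy)phenyl]-4-(4,4,5,5-tetramethyl-1,3,2-dioxaborolan-2-yl)but-3-en-1-yl}phenol | Oc1cc(OCc2ccccc2)cc(OCc2ccccc2)c1[C@H](c1ccc(OCc2ccccc2)c(OC)c1)[C@H](/C=C/B1OC(C)(C)C(C)(C)O1)c1cc(OCc2ccccc2)cc(OCc2ccccc2)c1
F2 | step 8 | 3,5-bis(benzyloxy)-2-{(1S,2S,3E)-1,4-bis[4-(benzyloxy)-3-methoxyphenyl]-2-[3,5-bis(benzyloxy)phenyl]but-3-en-1-yl}phenol | Oc1cc(OCc2ccccc2)cc(OCc2ccccc2)c1[C@H](c1ccc(OCc2ccccc2)c(OC)c1)[C@H](/C=C/c1ccc(OCc2ccccc2)c(OC)c1)c1cc(OCc2ccccc2)cc(OCc2ccccc2)c1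
F3 | step 8 | 3,5-bis(benzyloxy)-2-{(1S,2S,3E)-1,4-bis[4-(benzyloxy)-3-methoxyphenyl]-2-[3,5-bis(benzyloxy)phenyl]but-3-en-1-yl}phenyl trifluoromethanesulfonate | O=S(=O)(Oc1cc(OCc2ccccc2)cc(OCc2ccccc2)c1[C@H](c1ccc(OCc2ccccc2)c(OC)c1)[C@H](/C=C/c1ccc(OCc2ccccc2)c(OC)c1)c1cc(OCc2ccccc2)cc(OCc2ccccc2)c1)C(F)(F)F
F4 | step 2 | 5,7-bis(benzyloxy)-4-[4-(benzyloxy)-3-methoxyphenyl]-2H-chromen-2-one | O=c1cc(-c2ccc(OCc3ccccc3)c(OC)c2)c2c(OCc3ccccc3)cc(OCc3ccccc3)cc2o1
F5 | step 3 | (4S)-5,7-bis(benzyloxy)-4-[4-(benzyloxy)-3-methoxyphenyl]-3-bromo-3,4-dihydro-2H-chromen-2-one (both C3 epimers) | O=C1Oc2cc(OCc3ccccc3)cc(OCc3ccccc3)c2[C@H](c2ccc(OCc3ccccc3)c(OC)c2)C1Br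
F6 | step 3 | [3,5-bis(benzyloxy)phenyl]boronic acid | OB(O)c1cc(OCc2ccccc2)cc(OCc2ccccc2)c1
F7 | step 5 | 3,5-bis(benzyloxy)-2-{(1S,2R)-1-[4-(benzyloxy)-3-methoxyphenyl]-2-[3,5-bis(benzyloxy)phenyl]-4,4-dibromobut-3-en-1-yl}phenol | Oc1cc(OCc2ccccc2)cc(OCc2ccccc2)c1[C@H](c1ccc(OCc2ccccc2)c(OC)c1)[C@H](C=C(Br)Br)c1cc(OCc2ccccc2)cc(OCc2ccccc2)c1
F8 | step 9 | 2-[(1S,2S)-2-(3,5-dihydroxyphenyl)-1,4-bis(4-hydroxy-3-methoxyphenyl)but-3-yn-1-yl]-3,5-dihydroxyphenyl trifluoromethanesulfonate | O=S(=O)(Oc1cc(O)cc(O)c1[C@H](c1ccc(O)c(OC)c1)[C@H](C#Cc1ccc(O)c(OC)c1)c1cc(O)cc(O)c1)C(F)(F)F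
A1 | alternative 1 | isorhapontigenin, 5-[(E)-2-(4-hydroxy-3-methoxyphenyl)ethenyl]benzene-1,3-diol | COc1cc(/C=C/c2cc(O)cc(O)c2)ccc1O
A2 | alternative 1 | 8–8' bis(quinone methide) dimer of A1 (meso form drawn) | COC1=CC(=C[C@H](c2cc(O)cc(O)c2)[C@@H](C=C2C=CC(=O)C(OC)=C2)c2cc(O)cc(O)c2)C=CC1=O
A3 | alternative 2 | {2,4-bis(benzyloxy)-6-[(E)-2-[3,5-bis(benzyloxy)phenyl]ethenyl]phenyl}[4-(benzyloxy)-3-methoxyphenyl]methanol (racemic) | OC(c1ccc(OCc2ccccc2)c(OC)c1)c1c(OCc2ccccc2)cc(OCc2ccccc2)cc1/C=C/c1cc(OCc2ccccc2)cc(OCc2ccccc2)c1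
A4 | alternative 2 | 4,6-bis(benzyloxy)-1-{[4-(benzyloxy)-3-methoxybenzyl]sulfonyl}-3-[4-(benzyloxy)-3-methoxyphenyl]-2-[3,5-bis(benzyloxy)phenyl]-2,3-dihydro-1H-indene (racemic, 2,3-trans) | COc1cc(CS(=O)(=O)C2c3cc(OCc4ccccc4)cc(OCc4ccccc4)c3C(c3ccc(OCc4ccccc4)c(OC)c3)C2c2cc(OCc3ccccc3)cc(OCc3ccccc3)c2)ccc1OCc1ccccc1
A5 | alternative 3 | 4,6-bis(benzyloxy)-2-[3,5-bis(benzyloxy)phenyl]-1H-inden-1-one | O=C1C(c2cc(OCc3ccccc3)cc(OCc3ccccc3)c2)=Cc2c(OCc3ccccc3)cc(OCc3ccccc3)cc12
A6 | alternative 3 | (2S,3S)-4,6-bis(benzyloxy)-3-[4-(benzyloxy)-3-methoxyphenyl]-2-[3,5-bis(benzyloxy)phenyl]-2,3-dihydro-1H-inden-1-one | O=C1c2cc(OCc3ccccc3)cc(OCc3ccccc3)c2[C@H](c2ccc(OCc3ccccc3)c(OC)c2)[C@H]1c1cc(OCc2ccccc2)cc(OCc2ccccc2)c1
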